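The five-membered ring carries oxygen on C2 and C4, on both sides of its only CH2 group (C3). This 1,3-pattern is read as a cyclopent-2-enone (C4=O, C2=C3). Everything rests on making C2=C3 by ring-closing metathesis between a vinyl ketone on C5 and the vinyl group on quaternary C1 of a preformed cycloheptene. One operation completes the trans-hydroazulene and creates an enone whose faces are differentiated by the angular methyl. That enone then accepts oxygen (via boron) at C2 and isopropyl at C4. The precursor, a 1,2,7-trisubstituted cycloheptene, gets its three contiguous stereocentres from one dianionic Ireland–Claisen rearrangement of a chiral-pool β-hydroxy ester.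

Key step: step 9

Numbering used (daucane): C1 = ring-fusion carbon bearing CH3; C2 = CH–OAc; C3 = ring CH2; C4 = C(OH)(i-Pr); C5 = ring-fusion CH; C6 = CH–O-aroyl; C7 = CH2; C8 = C(CH3)=; C9 = =CH; C10 = CH2. α is the face of H-5 and β is the face of the C1 methyl.

Step 1
Reactants: 1 pent-1-en-4-yne
Product: 4 (2E)-3-methylhexa-2,5-dien-1-ol, via alkenylalane 2 (not isolated), via lithium aluminate 3 (not isolated)
Conditions: Me3Al (2 equiv), Cp2ZrCl2 (20 mol %), CH2Cl2, 0 °C to rt; n-BuLi, THF, −78 °C; (CH2O)n, to rt; aqueous work-up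
Reagents that add atoms: trimethylaluminium, C[Al](C)C; n-butyllithium, [Li]CCCC (in 3 only); formaldehyde as paraformaldehyde, C=O
Why: Zirconium-catalysed carboalumination adds CH3 and Al syn across the alkyne only (the alkene is inert), so hydroxymethylation of the derived aluminate fixes the E trisubstituted alkene whose geometry later defines C1.

Step 2
Reactants: 5 ethyl (R)-4-chloro-3-hydroxybutanoate
Product: 6 ethyl (R)-oxiran-2-ylacetate
Conditions: Ag2O, 1,2-dimethoxyethane, reflux
Reagents that add atoms: none
Why: Silver-assisted intramolecular Williamson closure displaces the primary chloride without touching the carbinol stereocentre and avoids the base-induced elimination to the 4-hydroxycrotonate.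

Step 3
Reactants: 6 ethyl (R)-oxiran-2-ylacetate
Product: 7 ethyl (S)-3-hydroxy-5-methylhex-5-enoate
Conditions: CH2=C(CH3)MgBr (1.5 equiv), CuI (15 mol %), THF, −40 °C; aq NH4Cl
Reagents that add atoms: isopropenylmagnesium bromide, CC(=C)[Mg]Br
Why: Copper-catalysed Grignard opening of the terminal epoxide at its CH2 (SN2) outruns ester attack at low temperature and leaves the stereocentre (future C6) untouched, the descriptor changing only through priorities.

Step 4
Reactants: 7 ethyl (S)-3-hydroxy-5-methylhex-5-enoate; 4 (2E)-3-methylhexa-2,5-dien-1-ol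
Product: 8 (2E)-3-methylhexa-2,5-dien-1-yl (S)-3-hydroxy-5-methylhex-5-enoate
Conditions: Ti(OEt)4 (25 mol %), toluene, 100 °C, ethanol distilled off
Reagents that add atoms: none
Why: Titanate-catalysed transesterification is neutral, tolerates the free β-hydroxyl and both dienes, introduces no foreign alkoxide and is driven by removal of ethanol.

Step 5
Reactants: 8 (2E)-3-methylhexa-2,5-dien-1-yl (S)-3-hydroxy-5-methylhex-5-enoate
Product: 10 (2S,3S)-3-ethenyl-2-[(1S)-1-hydroxy-3-methylbut-3-en-1-yl]-3-methylhex-5-enoic acid, via dilithium enolate alkoxide 9 (not isolated)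
Conditions: LDA (2.6 equiv), THF, −78 °C, then warm to 40 °C; 1 M HCl
Reagents that add atoms: lithium diisopropylamide, CC(C)[N-]C(C)C.[Li+] (lithium, in 9 only)
Why: In this dianionic Ireland–Claisen rearrangement the lithium chelate fixes the enolate geometry (C6 cis to OLi) and shields one face as in a Fráter–Seebach alkylation, so C5 forms anti to the C6 hydroxyl, while the chair transition state with the E alkene (allyl equatorial, methyl axial) sets quaternary C1 relative to C5.

Step 6
Reactants: 10 the hydroxy acid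
Product: 11 tert-butyldimethylsilyl (2S,3S)-2-[(1S)-1-(tert-butyldimethylsilyloxy)-3-methylbut-3-en-1-yl]-3-ethenyl-3-methylhex-5-enoate
Conditions: TBSOTf (2.4 equiv), 2,6-lutidine (3 equiv), CH2Cl2, 0 °C
Reagents that add atoms: tert-butyldimethylsilyl triflate, CC(C)(C)[Si](C)(C)OS(=O)(=O)C(F)(F)F
Why: One silylation protects the C6 hydroxyl for all basic steps ahead and turns the very hindered acid into a silyl ester that step 8 activates directly.

Step 7
Reactants: 11 the bis-silylated triene
Product: 12 tert-butyldimethylsilyl (1S,2S,7S)-7-(tert-butyldimethylsilyloxy)-2-ethenyl-2,5-dimethylcyclohept-4-ene-1-carboxylate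
Conditions: RuCl2(=CHPh)(PCy3)(H2IMes) (second-generation Grubbs catalyst, 5 mol %), CH2Cl2 (3 mM), 40 °C
Reagents that add atoms: none
Why: In this ring-closing metathesis the catalyst loads on the unhindered allyl group, from which only closure onto the methallyl group (seven-membered ring, C8=C9) is possible because the geminal vinyl would give a cyclobutene, and the neopentyl vinyl initiates too slowly to form the six-membered alternative.

Step 8
Reactants: 12 the cycloheptene silyl ester
Product: 14 1-[(1S,2S,7S)-7-(tert-butyldimethylsilyloxy)-2-ethenyl-2,5-dimethylcyclohept-4-en-1-yl]prop-2-en-1-one, via acid chloride 13 (not isolated)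
Conditions: (COCl)2, DMF (cat.), CH2Cl2, 0 °C to rt, evaporate; CH2=CHSnBu3, BnPdCl(PPh3)2 (3 mol %), CHCl3, CO (1 atm), 60 °C
Reagents that add atoms: oxalyl chloride, O=C(Cl)C(Cl)=O (chlorine, in 13 only); tributyl(vinyl)stannane, C=C[Sn](CCCC)(CCCC)CCCC
Why: Silyl esters give acid chlorides with oxalyl chloride/DMF under neutral conditions, and Stille acylation then delivers the vinyl ketone without the over-addition, C5 enolisation or β-elimination of the silyloxy group that a basic vinyl metal could cause.

Step 9
Reactants: 14 the cycloheptenyl vinyl ketone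
Product: 15 (3aS,4S,8aS)-4-(tert-butyldimethylsilyloxy)-6,8a-dimethyl-4,5,8,8a-tetrahydroazulen-3(3aH)-one (trans-fused; C2=C3, C4=O)
Conditions: RuCl2(=CH-C6H4-2-Oi-Pr)(H2IMes) (second-generation Hoveyda–Grubbs catalyst, 10 mol %), 1,4-benzoquinone (20 mol %), toluene (2 mM), 80 °C, argon sparge
Reagents that add atoms: none
Why: The ruthenium alkylidene first exchanges with the electron-neutral C1 vinyl group, the new alkylidene adds intramolecularly to the vinyl ketone with its carbon bonding to the carbonyl-bearing CH (the polarity-matched orientation that leaves Ru on the CH2 terminus), and cycloreversion releases the enone and Ru=CH2, loss of ethylene making the closure irreversible. The closest known reaction type is ring-closing metathesis of 1,6-dien-3-ones with an allylic quaternary carbon to 4,4-disubstituted cyclopent-2-enones. The one ring closed is the five-membered ring C1–C5, formed by joining the two internal vinyl carbons C2 and C3 of a 1,6-diene, and the trans fusion is reachable because the two arms sit trans on adjacent carbons of a flexible cycloheptene. No stereocentre is created; C1, C5 and C6 are carried over, and the neutral medium spares the epimerisable C5–H and the β-silyloxy ketone. The selectivity needed is reaction of the two monosubstituted alkenes only: the trisubstituted C8=C9 bond is inert, and because the seven-membered ring was closed in step 7 the faster six-ring closures (allyl onto enone, vinyl onto methallyl) that would lead to a decalin are no longer available.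

Step 10
Reactants: 15 the bicyclic enone
Product: 17 (1S,3aS,4S,8aR)-4-(tert-butyldimethylsilyloxy)-1-hydroxy-6,8a-dimethyl-1,3a,4,5,8,8a-hexahydroazulen-3(2H)-one (C2 α-OH), via pinacol boronate 16 (not isolated)
Conditions: B2pin2 (1.2 equiv), CuCl (5 mol %), DPEphos (5 mol %), NaOt-Bu (5 mol %), MeOH (2 equiv), THF, rt; then NaBO3·4H2O, THF/H2O, rt
Reagents that add atoms: bis(pinacolato)diboron, CC1(C)OB(OC1(C)C)B1OC(C)(C)C(C)(C)O1 (in 16 only); sodium perborate, [Na+].[O-]OB=O (oxygen at C2)
Why: In this copper-catalysed conjugate borylation with stereoretentive oxidation the copper–boryl species adds to C2 from the α face, opposite the axial angular methyl on neighbouring C1, so that C–B and then C–O are α (2S).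

Step 11
Reactants: 17 the β-hydroxy ketone
Product: 18 (1S,3R,3aS,4S,8aR)-4-(tert-butyldimethylsilyloxy)-6,8a-dimethyl-3-(propan-2-yl)-1,2,3,3a,4,5,8,8a-octahydroazulene-1,3-diol
Conditions: i-PrMgCl (3.5 equiv), anhydrous CeCl3 (3.5 equiv), THF, −78 °C; aq NH4Cl
Reagents that add atoms: isopropylmagnesium chloride, CC(C)[Mg]Cl
Why: The weakly basic organocerium reagent avoids enolisation, retro-aldol and β-hydride reduction, and after deprotonating the C2 hydroxyl it should attack C4=O from the α face, away from the 1,3-related axial angular methyl, placing isopropyl α and hydroxyl β (4R).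

Step 12
Reactants: 18 the diol
Product: 19 (1S,3R,3aS,4S,8aR)-4-(tert-butyldimethylsilyloxy)-3-hydroxy-6,8a-dimethyl-3-(propan-2-yl)-1,2,3,3a,4,5,8,8a-octahydroazulen-1-yl acetate
Conditions: Ac2O (1.5 equiv), DMAP (10 mol %), pyridine, CH2Cl2, 0 °C to rt
Reagents that add atoms: acetic anhydride, CC(=O)OC(C)=O
Why: DMAP-catalysed acylation takes the secondary C2 hydroxyl while the tertiary C4 hydroxyl stays free.

Step 13
Reactants: 19 the silyl ether acetate
Product: 20 (1S,3R,3aS,4S,8aR)-3,4-dihydroxy-6,8a-dimethyl-3-(propan-2-yl)-1,2,3,3a,4,5,8,8a-octahydroazulen-1-yl acetate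
Conditions: HF·pyridine, pyridine, THF, 0 °C to rt
Reagents that add atoms: none
Why: Buffered fluoride desilylation frees C6–OH without ionising the tertiary alcohol and without acyl migration, since the C2 acetate is trans to C4–OH and remote from C6.

Step 14
Reactants: 20 the diol acetate; 21 4-acetoxybenzoyl chloride
Product: 22 (1S,3R,3aS,4S,8aR)-1-acetoxy-3-hydroxy-6,8a-dimethyl-3-(propan-2-yl)-1,2,3,3a,4,5,8,8a-octahydroazulen-4-yl 4-acetoxybenzoate
Conditions: 21 (2 equiv), Et3N, DMAP, CH2Cl2, 40 °C
Reagents that add atoms: none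
Why: DMAP-catalysed acylation with the acid chloride reaches the only remaining secondary hydroxyl (C6), and the phenol is masked so that the acyl donor cannot self-condense.

Step 15
Reactants: 22 the protected diester
Product: 23 (1S,3R,3aS,4S,8aR)-1-acetoxy-3-hydroxy-6,8a-dimethyl-3-(propan-2-yl)-1,2,3,3a,4,5,8,8a-octahydroazulen-4-yl 4-hydroxybenzoate
Conditions: NH4OAc, MeOH/H2O (4:1), rt
Reagents that add atoms: none
Why: An aryl acetate is a far better acyl donor than the alkyl acetate or the benzoate, so neutral ammonium acetate-mediated hydrolysis removes only the phenolic acetate.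

Compound list
1 | pent-1-en-4-yne | C=CCC#C | starting material
2 | (E)-dimethyl(2-methylpenta-1,4-dien-1-yl)alane | C[Al](C)/C=C(\C)CC=C | intermediate
3 | lithium butyl(dimethyl)[(E)-2-methylpenta-1,4-dien-1-yl]aluminate | [Li+].CCCC[Al-](C)(C)/C=C(\C)CC=C | intermediate
4 | (2E)-3-methylhexa-2,5-dien-1-ol | OC/C=C(\C)CC=C | intermediate
5 | ethyl (R)-4-chloro-3-hydroxybutanoate | CCOC(=O)C[C@@H](O)CCl | starting material
6 | ethyl (R)-oxiran-2-ylacetate | CCOC(=O)C[C@@H]1CO1 | intermediate
7 | ethyl (S)-3-hydroxy-5-methylhex-5-enoate | CCOC(=O)C[C@@H](O)CC(C)=C | intermediate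
8 | (2E)-3-methylhexa-2,5-dien-1-yl (S)-3-hydroxy-5-methylhex-5-enoate | C=CC/C(C)=C/COC(=O)C[C@@H](O)CC(C)=C | intermediate
9 | dilithium enolate alkoxide of 8 (C6 cis to OLi) | C=CC/C(C)=C/CO/C(O[Li])=C/[C@@H](O[Li])CC(C)=C | intermediate
10 | (2S,3S)-3-ethenyl-2-[(1S)-1-hydroxy-3-methylbut-3-en-1-yl]-3-methylhex-5-enoic acid | OC(=O)[C@@H]([C@](C)(C=C)CC=C)[C@@H](O)CC(C)=C | intermediate
11 | bis-TBS derivative (silyl ester and C6 silyl ether) of 10 | CC(C)(C)[Si](C)(C)OC(=O)[C@@H]([C@](C)(C=C)CC=C)[C@@H](O[Si](C)(C)C(C)(C)C)CC(C)=C | intermediate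
12 | TBS (1S,2S,7S)-7-(TBSO)-2-ethenyl-2,5-dimethylcyclohept-4-ene-1-carboxylate | CC(C)(C)[Si](C)(C)OC(=O)[C@@H]1[C@@H](O[Si](C)(C)C(C)(C)C)CC(C)=CC[C@@]1(C)C=C | intermediate
13 | (1S,2S,7S)-7-(TBSO)-2-ethenyl-2,5-dimethylcyclohept-4-ene-1-carbonyl chloride | ClC(=O)[C@@H]1[C@@H](O[Si](C)(C)C(C)(C)C)CC(C)=CC[C@@]1(C)C=C | intermediate
14 | 1-[(1S,2S,7S)-7-(TBSO)-2-ethenyl-2,5-dimethylcyclohept-4-en-1-yl]prop-2-en-1-one | C=CC(=O)[C@@H]1[C@@H](O[Si](C)(C)C(C)(C)C)CC(C)=CC[C@@]1(C)C=C | intermediate
15 | (3aS,4S,8aS)-4-(TBSO)-6,8a-dimethyl-4,5,8,8a-tetrahydroazulen-3(3aH)-one | C1=CC(=O)[C@@H]2[C@@H](O[Si](C)(C)C(C)(C)C)CC(C)=CC[C@@]12C | intermediate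
16 | (1S,3aS,4S,8aS) C2 α-pinacolboronate of the saturated ketone | CC1(C)OB(OC1(C)C)[C@H]2CC(=O)[C@@H]3[C@@H](O[Si](C)(C)C(C)(C)C)CC(C)=CC[C@@]23C | intermediate
17 | (1S,3aS,4S,8aR)-4-(TBSO)-1-hydroxy-6,8a-dimethyl-1,3a,4,5,8,8a-hexahydroazulen-3(2H)-one | O[C@H]1CC(=O)[C@@H]2[C@@H](O[Si](C)(C)C(C)(C)C)CC(C)=CC[C@@]12C | intermediate
18 | (1S,3R,3aS,4S,8aR)-4-(TBSO)-6,8a-dimethyl-3-(propan-2-yl)octahydroazulene-1,3-diol | O[C@H]1C[C@@](O)(C(C)C)[C@@H]2[C@@H](O[Si](C)(C)C(C)(C)C)CC(C)=CC[C@@]12C | intermediate
19 | C2 acetate of 18 | CC(=O)O[C@H]1C[C@@](O)(C(C)C)[C@@H]2[C@@H](O[Si](C)(C)C(C)(C)C)CC(C)=CC[C@@]12C | intermediate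
20 | C2 acetate with free C4 and C6 hydroxyls | CC(=O)O[C@H]1C[C@@](O)(C(C)C)[C@@H]2[C@@H](O)CC(C)=CC[C@@]12C | intermediate
21 | 4-acetoxybenzoyl chloride | CC(=O)Oc1ccc(cc1)C(Cl)=O | starting material
22 | C2 acetate, C6 4-acetoxybenzoate | CC(=O)O[C@H]1C[C@@](O)(C(C)C)[C@@H]2[C@@H](OC(=O)c3ccc(OC(C)=O)cc3)CC(C)=CC[C@@]12C | intermediate
23 | (1S,3R,3aS,4S,8aR)-1-acetoxy-3-hydroxy-6,8a-dimethyl-3-(propan-2-yl)-1,2,3,3a,4,5,8,8a-octahydroazulen-4-yl 4-hydroxybenzoate | CC(=O)O[C@H]1C[C@@](O)(C(C)C)[C@@H]2[C@@H](OC(=O)c3ccc(O)cc3)CC(C)=CC[C@@]12C | target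

Total step count: 15. Longest linear sequence: 14 (steps 2 to 15, from compound 5).

Steps most likely to fail

**Step 9.** Both alkenes initiate poorly: one is neopentyl and the other is electron-poor. Catalyst decay, alkene isomerisation or intermolecular coupling may therefore overtake closure of the strained trans-fused enone. The fallback sets out from 14 and moves the closure to the alcohol oxidation level.
- Luche reduction (NaBH4, CeCl3·7H2O, MeOH, −78 °C) gives the divinyl carbinol F3, in which both carbinol epimers are usable.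
- The electron-neutral alkene of F3 is activated by its allylic hydroxyl and should close with RuCl2(=CHPh)(PCy3)(H2IMes) in CH2Cl2 at 40 °C to the bicyclic cyclopentenol F4.
- Oxidation with MnO2 returns to the route at 15.

**Step 11.** The metal alkoxide at C2 lies on the α face. It may erode the facial preference set by the angular methyl, and enolisation or retro-aldol cleavage may compete. The fallback sets out from 15 and reverses the order of events.
- i-PrMgCl/CeCl3 adds 1,2 to the enone while C2 is still planar and the α face is open. This gives the tertiary allylic alcohol F5.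
- Hydroxyl-directed oxymercuration follows (Hg(OAc)2, THF/H2O). Mercury is held on the β face near C3 by the C4 hydroxyl, and water attacks the distal C2 anti, from the α face. The disubstituted alkene reacts before the trisubstituted one, giving the organomercurial F6.
- NaBH4/NaOH demercuration comes back to the route at 18.

**Step 5.** The dianion may decompose (ketene loss, retro-aldol) before the slow rearrangement onto a fully substituted alkene terminus, and warming may loosen the chelate that controls the face. The fallback sets out from 8 and uses a neutral species instead.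
- TBSCl/imidazole gives the silyl ether ester F1.
- LDA in THF/DMPU with TBSCl gives the silyl ketene acetal F2 with the same enolate geometry (C6 trans to the allyloxy group).
- On warming, F2 undergoes the classical Ireland–Claisen rearrangement directly to the silyl ester. It rejoins the route at 11, with facial control now resting on the non-chelated silyloxy stereocentre.

Further compounds
F1 | step 5 | (2E)-3-methylhexa-2,5-dien-1-yl (S)-3-(tert-butyldimethylsilyloxy)-5-methylhex-5-enoate | C=CC/C(C)=C/COC(=O)C[C@@H](O[Si](C)(C)C(C)(C)C)CC(C)=C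
F2 | step 5 | TBS ketene acetal of F1 (C6 trans to the allyloxy group) | C=CC/C(C)=C/CO/C(O[Si](C)(C)C(C)(C)C)=C/[C@@H](O[Si](C)(C)C(C)(C)C)CC(C)=C
F3 | step 9 | 1-[(1R,2S,7S)-7-(TBSO)-2-ethenyl-2,5-dimethylcyclohept-4-en-1-yl]prop-2-en-1-ol (both carbinol epimers) | C=CC(O)[C@@H]1[C@@H](O[Si](C)(C)C(C)(C)C)CC(C)=CC[C@@]1(C)C=C
F4 | step 9 | trans-fused 4-(TBSO)-6,8a-dimethyl-3,3a,4,5,8,8a-hexahydroazulen-3-ol (both carbinol epimers) | C1=CC(O)[C@@H]2[C@@H](O[Si](C)(C)C(C)(C)C)CC(C)=CC[C@@]12C
F5 | step 11 | tertiary allylic alcohol, C4 β-OH and α-isopropyl, C2=C3 | C1=C[C@@](O)(C(C)C)[C@@H]2[C@@H](O[Si](C)(C)C(C)(C)C)CC(C)=CC[C@@]12C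
F6 | step 11 | C3 β-acetoxymercurio C2 α-hydroxy adduct of F5 | O[C@H]1[C@H]([Hg]OC(C)=O)[C@@](O)(C(C)C)[C@@H]2[C@@H](O[Si](C)(C)C(C)(C)C)CC(C)=CC[C@@]12C
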